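Ring C is cut at the aryl ether bond O1–C8a and at C2–C3, which reduces the chromanone to an aldol pair: the trimethylsilyl enol ether of an ortho-fluoro aryl methyl ketone (ring A) and O-benzylvanillin (ring B). The key step uses the C4 carbonyl twice, since it is beta to O1 and ortho to C8a: it supplies the enol nucleophile for an enantioselective Mukaiyama aldol (C2–C3), and then activates the neighbouring C–F bond for ring closure by the new C2 oxygen (O1–C8a), all in one flask. The C3 hydroxyl is then added trans to the aryl group by Rubottom oxidation; debenzylation and selective 7-O-prenylation finish the route.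

Key step: step 4

Assumption: the acyloxyborane of the (2S,3S)-tartrate series is taken to direct the enolsilane to the Si face of the aldehyde, by analogy with simple aryl methyl ketone enolsilanes; the sense would be checked on a model aldol and the (2R,3R) series used if it proves opposite.

Step 1
Reactants: 1 5-fluorobenzene-1,3-diol (5-fluororesorcinol); 2 acetic acid
Product: 3 1-(2-fluoro-4,6-dihydroxyphenyl)ethan-1-one
Conditions: ZnCl2, AcOH (neat), 140 °C
Reagents that add atoms: none
Why: Nencki-type Friedel–Crafts acylation of the resorcinol should take place para to one hydroxyl and ortho to the other, which here is the carbon next to fluorine, the position between the two hydroxyls being the hindered minor site; no stereocentre is formed.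

Step 2
Reactants: 3 1-(2-fluoro-4,6-dihydroxyphenyl)ethan-1-one
Product: 4 1-[2,4-bis(benzyloxy)-6-fluorophenyl]ethan-1-one
Conditions: BnBr, K2CO3, DMF, 60 °C
Reagents that add atoms: benzyl bromide, BrCc1ccccc1
Why: Williamson etherification of both phenoxides (the hydrogen-bonded ortho hydroxyl needs the warm polar medium) installs benzyl ethers that are inert to the Lewis acid, fluoride and dioxirane used later and leave together on hydrogenolysis.

Step 3
Reactants: 4 1-[2,4-bis(benzyloxy)-6-fluorophenyl]ethan-1-one
Product: 5 {[1-(2,4-bis(benzyloxy)-6-fluorophenyl)ethenyl]oxy}(trimethyl)silane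
Conditions: LiN(SiMe3)2, THF, −78 °C; then Me3SiCl
Reagents that add atoms: chlorotrimethylsilane, C[Si](C)(C)Cl
Why: Kinetic deprotonation at the only enolisable carbon and O-silylation of the lithium enolate should give the silyl enol ether needed for the Mukaiyama aldol.

Step 4
Reactants: 5 {[1-(2,4-bis(benzyloxy)-6-fluorophenyl)ethenyl]oxy}(trimethyl)silane (slight excess); 6 4-(benzyloxy)-3-methoxybenzaldehyde (O-benzylvanillin, limiting)
Product: 8 (2S)-5,7-bis(benzyloxy)-2-[4-(benzyloxy)-3-methoxyphenyl]-2,3-dihydro-4H-chromen-4-one, via silyl aldol adduct 7 (not isolated)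
Conditions: chiral acyloxyborane (CAB) from (2S,3S)-2-O-(2,6-diisopropoxybenzoyl)tartaric acid and 3,5-(CF3)2C6H3B(OH)2 (20 mol%), EtCN, −78 °C; then Bu4N[Ph3SiF2] (0.5 equiv), THF, −78 to −20 °C; AcOH quench
Reagents that add atoms: none
Why: The chiral acyloxyborane binds the aldehyde and the enolsilane adds to its Si face through an open transition state (Mukaiyama aldol) with silyl transfer to give 7; fluoride then frees the C2 alkoxide, which adds to the fluorine-bearing ring carbon ortho to the ketone and expels fluoride (SNAr through a Meisenheimer intermediate), the fluoride set free carrying on the desilylation. The closest known reaction types are the catalytic enantioselective Mukaiyama aldol of aryl methyl ketone enolsilanes with aromatic aldehydes and the intramolecular SNAr O-arylation of beta-hydroxy ortho-fluoroaryl ketones to chroman-4-ones. Ring C closes as a six-membered ring by addition–elimination at C8a, formally a 6-endo-trig conjugate addition to the ketone-conjugated C4a=C8a bond followed by loss of fluoride. C2 is set by the catalyst in the aldol event (Si-face attack gives S) and is carried unchanged through the ring closure because the C2–O bond is never broken. The step needs ring closure to outrun retro-aldol and beta-elimination, which the ortho acyl activation, the fluoride leaving group, the two benzyloxy groups lying meta to fluorine (no resonance deactivation), the low temperature and the acid quench should secure; the aldehyde is limiting so that no racemic background aldol follows fluoride addition, and only one ring carbon carries fluorine, so the site of closure is unambiguous.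

Step 5
Reactants: 8 (2S)-5,7-bis(benzyloxy)-2-[4-(benzyloxy)-3-methoxyphenyl]-2,3-dihydro-4H-chromen-4-one
Product: 11 (2R,3R)-5,7-bis(benzyloxy)-2-[4-(benzyloxy)-3-methoxyphenyl]-3-hydroxy-2,3-dihydro-4H-chromen-4-one, via silyl enol ether 9 (not isolated), via silyloxy epoxide 10 (not isolated)
Conditions: Me3SiOTf, Et3N, CH2Cl2, 0 °C; then dimethyldioxirane, acetone/CH2Cl2, −40 °C; then citric acid, THF/H2O, rt
Reagents that add atoms: dimethyldioxirane, CC1(C)OO1
Why: Rubottom oxidation: soft enolisation forms the silyl enol ether without a free enolate (so the ring aryloxide is not eliminated), the dioxirane should epoxidise the C3=C4 bond on the face opposite the C2 aryl group, and hydrolysis of the silyloxy epoxide leaves the new hydroxyl trans to the aryl group, which sets C3 as R under control of C2.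

Step 6
Reactants: 11 (2R,3R)-5,7-bis(benzyloxy)-2-[4-(benzyloxy)-3-methoxyphenyl]-3-hydroxy-2,3-dihydro-4H-chromen-4-one
Product: 12 (2R,3R)-3,5,7-trihydroxy-2-(4-hydroxy-3-methoxyphenyl)-2,3-dihydro-4H-chromen-4-one
Conditions: H2 (1 atm), 10% Pd/C, EtOAc/MeOH, rt
Reagents that add atoms: none
Why: Catalytic hydrogenolysis should cleave the three benzyl ethers under neutral conditions that leave the ketone, the cyclic benzylic ether and both stereocentres untouched.

Step 7
Reactants: 12 (2R,3R)-3,5,7-trihydroxy-2-(4-hydroxy-3-methoxyphenyl)-2,3-dihydro-4H-chromen-4-one; 13 1-bromo-3-methylbut-2-ene (prenyl bromide, 1.0 equiv)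
Product: 14 (2R,3R)-3,5-dihydroxy-2-(4-hydroxy-3-methoxyphenyl)-7-[(3-methylbut-2-en-1-yl)oxy]-2,3-dihydro-4H-chromen-4-one (target)
Conditions: K2CO3 (1.0 equiv), acetone, rt
Reagents that add atoms: none
Why: Williamson etherification: the 7-hydroxyl, para to the carbonyl, is the most acidic hydroxyl (the 5-hydroxyl is chelated, the guaiacyl hydroxyl is a weaker acid, the 3-hydroxyl is aliphatic), so one equivalent of carbonate should form only that phenoxide, which is alkylated by prenyl bromide at room temperature without touching C2 or C3.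

Compound list
1 | 5-fluorobenzene-1,3-diol | Oc1cc(O)cc(F)c1 | starting material
2 | acetic acid | CC(=O)O | starting material
3 | 1-(2-fluoro-4,6-dihydroxyphenyl)ethan-1-one | CC(=O)c1c(O)cc(O)cc1F | intermediate
4 | 1-[2,4-bis(benzyloxy)-6-fluorophenyl]ethan-1-one | CC(=O)c1c(F)cc(OCc2ccccc2)cc1OCc1ccccc1 | intermediate
5 | {[1-(2,4-bis(benzyloxy)-6-fluorophenyl)ethenyl]oxy}(trimethyl)silane | C=C(O[Si](C)(C)C)c1c(F)cc(OCc2ccccc2)cc1OCc1ccccc1 | intermediate
6 | 4-(benzyloxy)-3-methoxybenzaldehyde | COc1cc(C=O)ccc1OCc1ccccc1 | starting material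
7 | (3S)-3-[4-(benzyloxy)-3-methoxyphenyl]-1-[2,4-bis(benzyloxy)-6-fluorophenyl]-3-[(trimethylsilyl)oxy]propan-1-one (not isolated) | COc1cc([C@H](CC(=O)c2c(F)cc(OCc3ccccc3)cc2OCc2ccccc2)O[Si](C)(C)C)ccc1OCc1ccccc1 | intermediate
8 | (2S)-5,7-bis(benzyloxy)-2-[4-(benzyloxy)-3-methoxyphenyl]-2,3-dihydro-4H-chromen-4-one | COc1cc([C@H]2Oc3cc(OCc4ccccc4)cc(OCc4ccccc4)c3C(=O)C2)ccc1OCc1ccccc1 | intermediate
9 | {[(2S)-5,7-bis(benzyloxy)-2-[4-(benzyloxy)-3-methoxyphenyl]-2H-chromen-4-yl]oxy}(trimethyl)silane (not isolated) | COc1cc([C@H]2Oc3cc(OCc4ccccc4)cc(OCc4ccccc4)c3C(O[Si](C)(C)C)=C2)ccc1OCc1ccccc1 | intermediate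
10 | 3,4-epoxide of 9, oxirane oxygen anti to the 2-aryl group, trimethylsilyloxy on C4; (2R,3R,4R) in chromane numbering (not isolated) | COc1cc([C@H]2Oc3cc(OCc4ccccc4)cc(OCc4ccccc4)c3[C@]4(O[Si](C)(C)C)O[C@H]24)ccc1OCc1ccccc1 | intermediate
11 | (2R,3R)-5,7-bis(benzyloxy)-2-[4-(benzyloxy)-3-methoxyphenyl]-3-hydroxy-2,3-dihydro-4H-chromen-4-one | COc1cc([C@H]2Oc3cc(OCc4ccccc4)cc(OCc4ccccc4)c3C(=O)[C@@H]2O)ccc1OCc1ccccc1 | intermediate
12 | (2R,3R)-3,5,7-trihydroxy-2-(4-hydroxy-3-methoxyphenyl)-2,3-dihydro-4H-chromen-4-one | COc1cc([C@H]2Oc3cc(O)cc(O)c3C(=O)[C@@H]2O)ccc1O | intermediate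
13 | 1-bromo-3-methylbut-2-ene | CC(C)=CCBr | starting material
14 | (2R,3R)-3,5-dihydroxy-2-(4-hydroxy-3-methoxyphenyl)-7-[(3-methylbut-2-en-1-yl)oxy]-2,3-dihydro-4H-chromen-4-one | COc1cc([C@H]2Oc3cc(OCC=C(C)C)cc(O)c3C(=O)[C@@H]2O)ccc1O | target

Total step count: 7
Longest linear sequence: 7 steps (1 → 3 → 4 → 5 → 8 → 11 → 12 → 14)

Steps most likely to fail

Step 4 (key step). The Lewis-acid aldol may be slow or poorly face-selective with the electron-rich aldehyde. The freed alkoxide may also revert by retro-aldol, eliminate, or the product ring may reopen under the basic fluoride, all of which erode enantiopurity (recrystallisation of 8 would be the first remedy). Fallback: setting out from ketone 4 and aldehyde 6, Claisen–Schmidt condensation (KOH, EtOH, 0 °C to rt) should give (2E)-1-[2,4-bis(benzyloxy)-6-fluorophenyl]-3-[4-(benzyloxy)-3-methoxyphenyl]prop-2-en-1-one F1. Copper-catalysed enantioselective conjugate borylation (CuCl, NaOt-Bu, Josiphos-type bisphosphine of the antipode that gives the S boronate, B2pin2, MeOH, THF) should give the (3S)-beta-boryl ketone F2. Oxidation with NaBO3 (THF/H2O) should give the (3S)-beta-hydroxy ketone F3 with retention. The lithium alkoxide of F3 (LiN(SiMe3)2, THF, −78 to 0 °C) should then close ring C by SNAr, and the sequence rejoins the route at 8.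

Step 5. Beta-elimination of the ring oxygen during enol ether formation (ring opening to the chalcone) or oxidation of the electron-rich arenes by the dioxirane may compete. Fallback: setting out from 8, the ring is opened on purpose (KOH, EtOH) to the 2'-hydroxychalcone F4, and the phenol is capped (MOMCl, NaH, DMF) to give the methoxymethyl ether F5. Juliá–Colonna epoxidation (poly-L-leucine, urea–H2O2, DBU, THF) should give the (2R,3S)-epoxy ketone F6. HCl in MeOH (50 °C) should remove the acetal to the free phenol epoxide F7 (not isolated), which closes by attack of the phenol at the benzylic epoxide carbon with inversion. This should give the trans compound 11, where the route is rejoined.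

Step 7. Over-alkylation at the guaiacyl hydroxyl, C-alkylation of ring A, or base-induced epimerisation and ring contraction of the dihydroflavonol may occur. Fallback: setting out from 12, a Mitsunobu etherification (PPh3, diisopropyl azodicarboxylate, 3-methylbut-2-en-1-ol, THF, 0 °C) should alkylate only the most acidic hydroxyl (7-OH) under neutral conditions and give 14 directly; no new compound is made (F0).

Further compounds
F1 | step 4 | (2E)-1-[2,4-bis(benzyloxy)-6-fluorophenyl]-3-[4-(benzyloxy)-3-methoxyphenyl]prop-2-en-1-one | COc1cc(/C=C/C(=O)c2c(F)cc(OCc3ccccc3)cc2OCc2ccccc2)ccc1OCc1ccccc1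
F2 | step 4 | (3S)-3-[4-(benzyloxy)-3-methoxyphenyl]-1-[2,4-bis(benzyloxy)-6-fluorophenyl]-3-(4,4,5,5-tetramethyl-1,3,2-dioxaborolan-2-yl)propan-1-one | COc1cc([C@H](CC(=O)c2c(F)cc(OCc3ccccc3)cc2OCc2ccccc2)B2OC(C)(C)C(C)(C)O2)ccc1OCc1ccccc1
F3 | step 4 | (3S)-3-[4-(benzyloxy)-3-methoxyphenyl]-1-[2,4-bis(benzyloxy)-6-fluorophenyl]-3-hydroxypropan-1-one | COc1cc([C@H](CC(=O)c2c(F)cc(OCc3ccccc3)cc2OCc2ccccc2)O)ccc1OCc1ccccc1
F4 | step 5 | (2E)-1-[2,4-bis(benzyloxy)-6-hydroxyphenyl]-3-[4-(benzyloxy)-3-methoxyphenyl]prop-2-en-1-one | COc1cc(/C=C/C(=O)c2c(O)cc(OCc3ccccc3)cc2OCc2ccccc2)ccc1OCc1ccccc1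
F5 | step 5 | (2E)-1-[2,4-bis(benzyloxy)-6-(methoxymethoxy)phenyl]-3-[4-(benzyloxy)-3-methoxyphenyl]prop-2-en-1-one | COc1cc(/C=C/C(=O)c2c(OCOC)cc(OCc3ccccc3)cc2OCc2ccccc2)ccc1OCc1ccccc1
F6 | step 5 | [2,4-bis(benzyloxy)-6-(methoxymethoxy)phenyl]{(2R,3S)-3-[4-(benzyloxy)-3-methoxyphenyl]oxiran-2-yl}methanone | COc1cc([C@@H]2O[C@H]2C(=O)c2c(OCOC)cc(OCc3ccccc3)cc2OCc2ccccc2)ccc1OCc1ccccc1
F7 | step 5 | [2,4-bis(benzyloxy)-6-hydroxyphenyl]{(2R,3S)-3-[4-(benzyloxy)-3-methoxyphenyl]oxiran-2-yl}methanone | COc1cc([C@@H]2O[C@H]2C(=O)c2c(O)cc(OCc3ccccc3)cc2OCc2ccccc2)ccc1OCc1ccccc1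
F0 | step 7 | none | none
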